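**Plan**
- Retrosynthetic cuts, in order: the two 3-O-galloyl esters and all benzyl ethers; O1–C8a of the lower unit (ring F); lower C2–C1′ (ring E); lower C4–C4a (chain to ring D); upper C4–lower C6 (interflavan bond).
- Forward: rings A–C come intact from (−)-epicatechin, which is benzylated, silylated and oxidised at C4. Ring D comes from 5-chlororesorcinol and is joined to upper C4 through its carbon between the two ether oxygens by boron-directed ipso substitution.
- The three-carbon chain follows: C4 of a D-tartrate acetonide alkylates ring D next to chlorine, and the remaining tartrate carboxyl (C1) becomes an N-acyloxyphthalimide.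
- Enabling feature: lower C2, C3 and C4 with O1 and O3 are C2, C3 and C4 of tartaric acid with its two hydroxyls. Ring E can therefore replace the C1 carboxyl by iron-catalysed decarboxylative arylation on the dioxolane, and ring F is closed last by Pd-catalysed C8a–O1 bond formation from the aryl chloride.
- Stereochemistry: upper C2/C3 from (−)-epicatechin; upper C4 by trans attack on the C4 cation; lower C3 from D-tartaric acid; lower C2 set in the arylation, trans to the C3 arm on the dioxolane. Ring F closes at oxygen with retention, so the threo diol becomes the 2,3-cis flavan.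

Key step: step 16

Remark: flavan numbering (C2–C4, C4a–C8a; rings A–C upper, D–F lower) is used for the lower unit also before ring F exists; dimethyl 2,3-O-isopropylidene-D-tartrate (the acetonide diester of D-(−)-tartaric acid) and 3,4,5-tris(benzyloxy)benzoic acid are taken as purchasable; Bn = benzyl, TBS = tert-butyldimethylsilyl.

**Route**

Step 1
Reactants: 1 (−)-epicatechin
Product: 2 5,7,3′,4′-tetra-O-benzyl-(−)-epicatechin
Conditions: BnBr (4.4 equiv), K2CO3, DMF, 0 °C → rt
Reagents that add atoms: benzyl bromide, BrCc1ccccc1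
Why: Williamson etherification under carbonate alkylates only the four phenols, the secondary 3-hydroxyl being far less acidic, and leaves C2 and C3 of the chiral-pool flavan untouched.

Step 2
Reactants: 2 5,7,3′,4′-tetra-O-benzyl-(−)-epicatechin
Product: 3 5,7,3′,4′-tetra-O-benzyl-3-O-TBS-(−)-epicatechin
Conditions: TBSCl, imidazole, DMF, rt
Reagents that add atoms: tert-butyldimethylsilyl chloride, CC(C)(C)[Si](C)(C)Cl
Why: Standard silylation of the lone secondary alcohol gives an ether that tolerates Lewis acid, organomagnesium reagents and hydroxide and that shields the α-face at C4 in the later coupling.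

Step 3
Reactants: 3 5,7,3′,4′-tetra-O-benzyl-3-O-TBS-(−)-epicatechin
Product: 4 5,7,3′,4′-tetra-O-benzyl-3-O-TBS-4β-(2-ethoxyethoxy)-(−)-epicatechin (2,3-cis-3,4-trans)
Conditions: DDQ (1.5 equiv), 2-ethoxyethanol (5 equiv), CH2Cl2, rt
Reagents that add atoms: 2-ethoxyethanol, CCOCCO
Why: DDQ abstracts hydride from C4, benzylic to the trioxygenated ring A (oxidative benzylic etherification), and the alcohol adds to the cation on the face opposite the 3-silyloxy and 2-aryl groups, which gives the 4β-ether as a Lewis-acid-labile leaving group.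

Step 4
Reactants: 5 5-chlororesorcinol
Product: 6 5-chloro-2-iodoresorcinol
Conditions: I2 (1.05 equiv), NaHCO3, H2O/THF, 0 °C → rt
Reagents that add atoms: iodine, II
Why: Electrophilic iodination of resorcinols with I2 in aqueous bicarbonate goes to the carbon between the two hydroxyls, and here the other positions are additionally hindered and deactivated by the neighbouring chlorine.

Step 5
Reactants: 6 5-chloro-2-iodoresorcinol
Product: 7 1,3-bis(benzyloxy)-5-chloro-2-iodobenzene
Conditions: BnBr (2.2 equiv), K2CO3, DMF, rt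
Reagents that add atoms: benzyl bromide, BrCc1ccccc1
Why: Williamson etherification of both phenols gives the ring D diether with the protecting groups used throughout.

Step 6
Reactants: 7 1,3-bis(benzyloxy)-5-chloro-2-iodobenzene
Product: 8 1,3-bis(benzyloxy)-4-bromo-5-chloro-2-iodobenzene
Conditions: NBS (1.0 equiv), MeCN, 0 °C → rt
Reagents that add atoms: N-bromosuccinimide, O=C1CCC(=O)N1Br
Why: Electrophilic aromatic bromination can only occur at the two equivalent free positions, each para to one benzyloxy group and ortho to chlorine, and the first bromine deactivates the ring against a second.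

Step 7
Reactants: 8 1,3-bis(benzyloxy)-4-bromo-5-chloro-2-iodobenzene
Product: 11 [2,6-bis(benzyloxy)-3-bromo-4-chlorophenyl]boronic acid, via arylmagnesium chloride 9 (not isolated), via dimethyl arylboronate 10 (not isolated)
Conditions: iPrMgCl·LiCl, THF, −40 °C; B(OMe)3, −40 °C → rt; aq. NH4Cl
Reagents that add atoms: trimethyl borate, COB(OC)OC; water, O
Why: Iodine–magnesium exchange is far faster than exchange of bromine or chlorine and the two flanking ether oxygens stabilise the arylmagnesium, which is borylated and hydrolysed to place boron on the future C6 of ring D.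

Step 8
Reactants: 4 5,7,3′,4′-tetra-O-benzyl-3-O-TBS-4β-(2-ethoxyethoxy)-(−)-epicatechin; 11 [2,6-bis(benzyloxy)-3-bromo-4-chlorophenyl]boronic acid
Product: 12 4β-[2,6-bis(benzyloxy)-3-bromo-4-chlorophenyl]-5,7,3′,4′-tetra-O-benzyl-3-O-TBS-(−)-epicatechin (2,3-cis-3,4-trans)
Conditions: 11 (2 equiv), TMSOTf (0.3 equiv), CH2Cl2, −78 → −40 °C, slow addition of 4
Reagents that add atoms: none
Why: The Lewis acid ionises the C4 ether to the benzylic cation, which replaces boron at the ipso carbon of 11 (boron-directed Friedel–Crafts arylation, known for flavan C8-boronic acids in 4→8 couplings); the aryl group enters the β-face, trans to the 3-silyloxy and 2-aryl groups, which sets upper C4, and the C–B bond fixes the site between the two benzyloxy groups, the future lower C6.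

Step 9
Reactants: 13 dimethyl (4S,5S)-2,2-dimethyl-1,3-dioxolane-4,5-dicarboxylate (dimethyl 2,3-O-isopropylidene-D-tartrate)
Product: 14 methyl (4S,5R)-5-(hydroxymethyl)-2,2-dimethyl-1,3-dioxolane-4-carboxylate
Conditions: NaBH4 (0.6 equiv), MeOH, 0 °C
Reagents that add atoms: none
Why: NaBH4 reduces α-alkoxy esters in methanol, and with a limited charge of hydride the C2-symmetric diester should give mainly the mono-alcohol (desymmetrising mono-reduction), diol and unchanged diester being separable; neither stereocentre is touched.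

Step 10
Reactants: 14 methyl (4S,5R)-5-(hydroxymethyl)-2,2-dimethyl-1,3-dioxolane-4-carboxylate
Product: 15 methyl (4S,5R)-2,2-dimethyl-5-[(trifluoromethylsulfonyloxy)methyl]-1,3-dioxolane-4-carboxylate
Conditions: Tf2O, 2,6-lutidine, CH2Cl2, −78 °C; used at once
Reagents that add atoms: triflic anhydride, O=S(=O)(OS(=O)(=O)C(F)(F)F)C(F)(F)F
Why: Sulfonylation of the primary alcohol with a hindered pyridine base gives the alkylating agent, which is not stored because β-alkoxy triflates decompose on standing.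

Step 11
Reactants: 12 4β-[2,6-bis(benzyloxy)-3-bromo-4-chlorophenyl]-5,7,3′,4′-tetra-O-benzyl-3-O-TBS-(−)-epicatechin; 15 methyl (4S,5R)-2,2-dimethyl-5-[(trifluoromethylsulfonyloxy)methyl]-1,3-dioxolane-4-carboxylate
Product: 17 methyl ester in which the bromine of 12 is replaced by the [(4R,5S)-5-(methoxycarbonyl)-2,2-dimethyl-1,3-dioxolan-4-yl]methyl group, via arylmagnesium chloride 16 (not isolated)
Conditions: iPrMgCl·LiCl (1.15 equiv), THF, 0 °C; then CuBr·SMe2 (10 mol %), 15 (1.5 equiv), −30 → 0 °C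
Reagents that add atoms: none
Why: Bromine–magnesium exchange is accelerated by the ortho chlorine and ortho ether oxygen and leaves the aryl chloride alone, and the arylmagnesium is alkylated by the primary triflate under copper catalysis (copper-catalysed Grignard–triflate coupling, known for tartrate-derived triflates), which joins tartrate C4 to C4a of ring D without touching a stereocentre.

Step 12
Reactants: 17 methyl ester (dioxolane CO2Me)
Product: 18 carboxylic acid (17 with CO2H in place of CO2Me)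
Conditions: LiOH·H2O, THF/MeOH/H2O, 0 °C → rt; 1 M HCl to pH 4 at 0 °C
Reagents that add atoms: lithium hydroxide, [Li+].[OH-]
Why: Saponification of the unhindered α-alkoxy methyl ester is fast and spares silyl and benzyl ethers, cold mild acidification spares the acetonide, and any epimerisation at the carboxyl-bearing carbon is harmless because that centre is erased in step 16.

Step 13
Reactants: 18 carboxylic acid
Product: 19 N-acyloxyphthalimide (1,3-dioxoisoindolin-2-yl ester) of 18
Conditions: N-hydroxyphthalimide, DIC, DMAP (cat.), CH2Cl2, rt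
Reagents that add atoms: N-hydroxyphthalimide, O=C1N(O)C(=O)c2ccccc12
Why: Carbodiimide coupling (Steglich-type esterification) turns the acid into the redox-active ester needed for single-electron decarboxylation.

Step 14
Reactants: 20 4-bromocatechol
Product: 21 1,2-bis(benzyloxy)-4-bromobenzene
Conditions: BnBr (2.2 equiv), K2CO3, DMF, rt
Reagents that add atoms: benzyl bromide, BrCc1ccccc1
Why: Williamson etherification protects the catechol of ring E as benzyl ethers that fall in the final hydrogenolysis.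

Step 15
Reactants: 21 1,2-bis(benzyloxy)-4-bromobenzene
Product: 23 [3,4-bis(benzyloxy)phenyl]zinc chloride (THF solution), via arylmagnesium bromide 22 (not isolated)
Conditions: Mg, LiCl, THF, rt; then ZnCl2 (1.0 equiv), 0 °C → rt; titrated and used directly
Reagents that add atoms: zinc chloride, Cl[Zn]Cl
Why: Magnesium insertion followed by transmetalation gives an arylzinc halide that is mild enough to tolerate the activated ester, acetonide and aryl chloride of 19.

Step 16
Reactants: 19 N-acyloxyphthalimide; 23 [3,4-bis(benzyloxy)phenyl]zinc chloride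
Product: 24 (4R,5R)-trans-dioxolane: 17 with the CO2Me group replaced by 3,4-bis(benzyloxy)phenyl (ring E on lower C2)
Conditions: 23 (2.5 equiv), Fe(acac)3 (20 mol %), 1,2-bis(diphenylphosphino)benzene (24 mol %), THF/toluene, rt
Reagents that add atoms: none
Why: The arylzinc reduces Fe(acac)3 to a low-valent aryliron–diphosphine species that transfers one electron to the phthalimide ester; the radical anion loses phthalimide anion and CO2 and leaves the dioxolan-4-yl radical at lower C2. The radical is captured at iron and the C2–aryl bond forms by reductive elimination, the closest known reaction being the iron- or nickel-catalysed decarboxylative Negishi-type arylation of redox-active esters, tartrate-derived dioxolane esters included. No ring is closed. The new stereocentre at lower C2 is controlled by the neighbouring C3 centre from D-tartrate: on the five-membered acetonide the aryl group is delivered to the face opposite the bulky ring D methylene arm, which gives the trans-dioxolane whatever the configuration of the carboxyl carbon was. The step needs chemoselectivity for the activated ester over the aryl chloride of ring D, secured because this iron catalyst does not insert into unactivated aryl chlorides at room temperature, and it needs trans selectivity, secured by the C3 substituent; benzyl ethers, the silyl ether and the acetonide are inert to the arylzinc.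

Step 17
Reactants: 24 trans-dioxolane carrying ring E
Product: 25 (1R,2R)-threo diol (lower C2–OH and C3–OH free)
Conditions: AcOH/H2O/THF (4:1:1), 45 °C
Reagents that add atoms: none
Why: Acid-catalysed hydrolysis of the isopropylidene acetal frees the threo diol under mild aqueous conditions, so that the hindered silyl ether survives and the electron-rich benzylic C2–O bond does not ionise.

Step 18
Reactants: 25 threo diol
Product: 26 lower 3-O-TBS ether with free benzylic C2 hydroxyl
Conditions: TBSCl (1.1 equiv), imidazole, DMF, 0 °C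
Reagents that add atoms: tert-butyldimethylsilyl chloride, CC(C)(C)[Si](C)(C)Cl
Why: Silylation discriminates by hindrance and nucleophilicity, since O3 sits on a carbon bearing a methylene whereas the benzylic O2 sits on a carbon bearing an aryl ring and is less nucleophilic, so the mono-ether at O3 should predominate and leave the C2 hydroxyl free for ring closure.

Step 19
Reactants: 26 lower 3-O-TBS ether
Product: 27 3,3″-bis-O-TBS-octa-O-benzyl procyanidin B5 (ring F closed; lower unit 2R,3R)
Conditions: Pd(OAc)2 (5 mol %), 2-(di-tert-butylphosphino)-1,1′-binaphthyl (6 mol %), Cs2CO3, toluene, 80 °C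
Reagents that add atoms: none
Why: In this intramolecular Buchwald–Hartwig etherification zerovalent palladium formed in situ inserts into the C8a–Cl bond, the C2 alkoxide binds and C–O reductive elimination closes the six-membered ring F; the C2–O bond is never broken, so the threo arrangement is carried over unchanged as the 2,3-cis flavan.

Step 20
Reactants: 27 bis-silyl ether
Product: 28 5,7,3′,4′,5″,7″,3‴,4‴-octa-O-benzyl procyanidin B5 (both 3-hydroxyls free)
Conditions: Bu4NF, THF, rt → 50 °C; aq. NH4Cl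
Reagents that add atoms: none
Why: Fluoride cleaves both secondary silyl ethers, and no base-sensitive group is present at this stage.

Step 21
Reactants: 28 octa-O-benzyl procyanidin B5; 29 3,4,5-tris(benzyloxy)benzoic acid
Product: 30 octa-O-benzyl procyanidin B5 3,3″-bis[3,4,5-tris(benzyloxy)benzoate]
Conditions: 29 (4 equiv), DCC, DMAP, CH2Cl2, rt
Reagents that add atoms: none
Why: Steglich esterification with excess acid acylates both hindered secondary alcohols, as is usual for benzylated procyanidin diols, and involves no stereocentre.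

Step 22
Reactants: 30 perbenzylated digallate
Product: 31 procyanidin B-5 3,3′-di-O-gallate
Conditions: H2 (1 atm), Pd(OH)2/C, THF/MeOH/H2O, rt
Reagents that add atoms: none
Why: Hydrogenolysis removes all fourteen benzyl ethers under neutral conditions that leave the galloyl esters and the interflavan bond intact.

**Compound list**

1 | (−)-epicatechin, (2R,3R) | O[C@@H]1Cc2c(O)cc(O)cc2O[C@@H]1c1ccc(O)c(O)c1 | starting material
2 | 5,7,3′,4′-tetra-O-benzyl-(−)-epicatechin, (2R,3R) | O[C@@H]1Cc2c(OCc9ccccc9)cc(OCc9ccccc9)cc2O[C@@H]1c1ccc(OCc9ccccc9)c(OCc9ccccc9)c1 | intermediate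
3 | 5,7,3′,4′-tetra-O-benzyl-3-O-TBS-(−)-epicatechin | CC(C)(C)[Si](C)(C)O[C@@H]1Cc2c(OCc9ccccc9)cc(OCc9ccccc9)cc2O[C@@H]1c1ccc(OCc9ccccc9)c(OCc9ccccc9)c1 | intermediate
4 | 5,7,3′,4′-tetra-O-benzyl-3-O-TBS-4β-(2-ethoxyethoxy)-(−)-epicatechin (2,3-cis-3,4-trans) | CC(C)(C)[Si](C)(C)O[C@@H]1[C@@H](OCCOCC)c2c(OCc9ccccc9)cc(OCc9ccccc9)cc2O[C@@H]1c1ccc(OCc9ccccc9)c(OCc9ccccc9)c1 | intermediate
5 | 5-chlororesorcinol | Oc1cc(O)cc(Cl)c1 | starting material
6 | 5-chloro-2-iodoresorcinol | Oc1cc(Cl)cc(O)c1I | intermediate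
7 | 1,3-bis(benzyloxy)-5-chloro-2-iodobenzene | Ic1c(OCc9ccccc9)cc(Cl)cc1OCc9ccccc9 | intermediate
8 | 1,3-bis(benzyloxy)-4-bromo-5-chloro-2-iodobenzene | Ic1c(OCc9ccccc9)cc(Cl)c(Br)c1OCc9ccccc9 | intermediate
9 | [2,6-bis(benzyloxy)-3-bromo-4-chlorophenyl]magnesium chloride (not isolated) | Cl[Mg]c1c(OCc9ccccc9)cc(Cl)c(Br)c1OCc9ccccc9 | intermediate
10 | dimethyl [2,6-bis(benzyloxy)-3-bromo-4-chlorophenyl]boronate (not isolated) | COB(OC)c1c(OCc9ccccc9)cc(Cl)c(Br)c1OCc9ccccc9 | intermediate
11 | [2,6-bis(benzyloxy)-3-bromo-4-chlorophenyl]boronic acid | OB(O)c1c(OCc9ccccc9)cc(Cl)c(Br)c1OCc9ccccc9 | intermediate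
12 | 4β-[2,6-bis(benzyloxy)-3-bromo-4-chlorophenyl]-5,7,3′,4′-tetra-O-benzyl-3-O-TBS-(−)-epicatechin (2,3-cis-3,4-trans) | CC(C)(C)[Si](C)(C)O[C@@H]1[C@@H](c3c(OCc9ccccc9)cc(Cl)c(Br)c3OCc9ccccc9)c2c(OCc9ccccc9)cc(OCc9ccccc9)cc2O[C@@H]1c1ccc(OCc9ccccc9)c(OCc9ccccc9)c1 | intermediate
13 | dimethyl (4S,5S)-2,2-dimethyl-1,3-dioxolane-4,5-dicarboxylate (D-tartrate acetonide diester) | COC(=O)[C@H]1OC(C)(C)O[C@@H]1C(=O)OC | starting material
14 | methyl (4S,5R)-5-(hydroxymethyl)-2,2-dimethyl-1,3-dioxolane-4-carboxylate | OC[C@H]1OC(C)(C)O[C@@H]1C(=O)OC | intermediate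
15 | methyl (4S,5R)-2,2-dimethyl-5-[(trifluoromethylsulfonyloxy)methyl]-1,3-dioxolane-4-carboxylate | FC(F)(F)S(=O)(=O)OC[C@H]1OC(C)(C)O[C@@H]1C(=O)OC | intermediate
16 | arylmagnesium chloride from 12 (MgCl in place of Br; not isolated) | CC(C)(C)[Si](C)(C)O[C@@H]1[C@@H](c3c(OCc9ccccc9)cc(Cl)c([Mg]Cl)c3OCc9ccccc9)c2c(OCc9ccccc9)cc(OCc9ccccc9)cc2O[C@@H]1c1ccc(OCc9ccccc9)c(OCc9ccccc9)c1 | intermediate
17 | methyl ester: 12 with Br replaced by [(4R,5S)-5-(methoxycarbonyl)-2,2-dimethyl-1,3-dioxolan-4-yl]methyl (trans-dioxolane) | CC(C)(C)[Si](C)(C)O[C@@H]1[C@@H](c3c(OCc9ccccc9)cc(Cl)c(C[C@H]4OC(C)(C)O[C@@H]4C(=O)OC)c3OCc9ccccc9)c2c(OCc9ccccc9)cc(OCc9ccccc9)cc2O[C@@H]1c1ccc(OCc9ccccc9)c(OCc9ccccc9)c1 | intermediate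
18 | carboxylic acid: 17 with CO2H in place of CO2Me, (4R,5S)-dioxolane | CC(C)(C)[Si](C)(C)O[C@@H]1[C@@H](c3c(OCc9ccccc9)cc(Cl)c(C[C@H]4OC(C)(C)O[C@@H]4C(=O)O)c3OCc9ccccc9)c2c(OCc9ccccc9)cc(OCc9ccccc9)cc2O[C@@H]1c1ccc(OCc9ccccc9)c(OCc9ccccc9)c1 | intermediate
19 | N-acyloxyphthalimide (1,3-dioxoisoindolin-2-yl ester) of 18 | CC(C)(C)[Si](C)(C)O[C@@H]1[C@@H](c3c(OCc9ccccc9)cc(Cl)c(C[C@H]4OC(C)(C)O[C@@H]4C(=O)ON5C(=O)c6ccccc6C5=O)c3OCc9ccccc9)c2c(OCc9ccccc9)cc(OCc9ccccc9)cc2O[C@@H]1c1ccc(OCc9ccccc9)c(OCc9ccccc9)c1 | intermediate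
20 | 4-bromocatechol | Oc1ccc(Br)cc1O | starting material
21 | 1,2-bis(benzyloxy)-4-bromobenzene | Brc1ccc(OCc9ccccc9)c(OCc9ccccc9)c1 | intermediate
22 | [3,4-bis(benzyloxy)phenyl]magnesium bromide (not isolated) | Br[Mg]c1ccc(OCc9ccccc9)c(OCc9ccccc9)c1 | intermediate
23 | [3,4-bis(benzyloxy)phenyl]zinc chloride | Cl[Zn]c1ccc(OCc9ccccc9)c(OCc9ccccc9)c1 | intermediate
24 | (4R,5R)-trans-dioxolane: ring E [3,4-bis(benzyloxy)phenyl] on lower C2 and the chlorinated ring D with the upper unit on the C4 methylene | CC(C)(C)[Si](C)(C)O[C@@H]1[C@@H](c3c(OCc9ccccc9)cc(Cl)c(C[C@H]4OC(C)(C)O[C@@H]4c5ccc(OCc9ccccc9)c(OCc9ccccc9)c5)c3OCc9ccccc9)c2c(OCc9ccccc9)cc(OCc9ccccc9)cc2O[C@@H]1c1ccc(OCc9ccccc9)c(OCc9ccccc9)c1 | intermediate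
25 | (1R,2R)-threo diol from 24 (lower C2–OH and C3–OH free) | CC(C)(C)[Si](C)(C)O[C@@H]1[C@@H](c3c(OCc9ccccc9)cc(Cl)c(C[C@@H](O)[C@H](O)c5ccc(OCc9ccccc9)c(OCc9ccccc9)c5)c3OCc9ccccc9)c2c(OCc9ccccc9)cc(OCc9ccccc9)cc2O[C@@H]1c1ccc(OCc9ccccc9)c(OCc9ccccc9)c1 | intermediate
26 | (1R,2R)-diol mono-ether: lower O3–TBS with free benzylic C2–OH | CC(C)(C)[Si](C)(C)O[C@@H]1[C@@H](c3c(OCc9ccccc9)cc(Cl)c(C[C@@H](O[Si](C)(C)C(C)(C)C)[C@H](O)c5ccc(OCc9ccccc9)c(OCc9ccccc9)c5)c3OCc9ccccc9)c2c(OCc9ccccc9)cc(OCc9ccccc9)cc2O[C@@H]1c1ccc(OCc9ccccc9)c(OCc9ccccc9)c1 | intermediate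
27 | 3,3″-bis-O-TBS-octa-O-benzyl procyanidin B5 [epicatechin-(4β→6)-epicatechin; both units 2R,3R] | CC(C)(C)[Si](C)(C)O[C@@H]1[C@@H](c3c(OCc9ccccc9)cc4c(c3OCc9ccccc9)C[C@@H](O[Si](C)(C)C(C)(C)C)[C@@H](c5ccc(OCc9ccccc9)c(OCc9ccccc9)c5)O4)c2c(OCc9ccccc9)cc(OCc9ccccc9)cc2O[C@@H]1c1ccc(OCc9ccccc9)c(OCc9ccccc9)c1 | intermediate
28 | octa-O-benzyl procyanidin B5 (both 3-hydroxyls free) | O[C@@H]1[C@@H](c3c(OCc9ccccc9)cc4c(c3OCc9ccccc9)C[C@@H](O)[C@@H](c5ccc(OCc9ccccc9)c(OCc9ccccc9)c5)O4)c2c(OCc9ccccc9)cc(OCc9ccccc9)cc2O[C@@H]1c1ccc(OCc9ccccc9)c(OCc9ccccc9)c1 | intermediate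
29 | 3,4,5-tris(benzyloxy)benzoic acid | OC(=O)c1cc(OCc9ccccc9)c(OCc9ccccc9)c(OCc9ccccc9)c1 | starting material
30 | octa-O-benzyl procyanidin B5 3,3″-bis[3,4,5-tris(benzyloxy)benzoate] | O=C(O[C@@H]1[C@@H](c3c(OCc9ccccc9)cc4c(c3OCc9ccccc9)C[C@@H](OC(=O)c6cc(OCc9ccccc9)c(OCc9ccccc9)c(OCc9ccccc9)c6)[C@@H](c5ccc(OCc9ccccc9)c(OCc9ccccc9)c5)O4)c2c(OCc9ccccc9)cc(OCc9ccccc9)cc2O[C@@H]1c1ccc(OCc9ccccc9)c(OCc9ccccc9)c1)c1cc(OCc9ccccc9)c(OCc9ccccc9)c(OCc9ccccc9)c1 | intermediate
31 | procyanidin B-5 3,3′-di-O-gallate | O=C(O[C@@H]1[C@@H](c2c(O)cc3c(c2O)C[C@@H](OC(=O)c2cc(O)c(O)c(O)c2)[C@@H](c2ccc(O)c(O)c2)O3)c2c(O)cc(O)cc2O[C@@H]1c1ccc(O)c(O)c1)c1cc(O)c(O)c(O)c1 | target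

**Step count and risks**

Total: 22 steps. Longest linear sequence: 15 steps (5-chlororesorcinol to the target: steps 4–8, 11–13 and 16–22).

Step 8 (interflavan junction). The boronic acid carries chlorine and bromine and is a weak nucleophile, so the C4 cation may instead attack the free C6/C8 positions of ring A of a second molecule of 4, and 11 may lose boron by protonation before ipso attack. The fallback makes the 4→6 bond on a closed lower flavan by bromine capping; it sets out from 3 and comes back at 27, and it gives up the tartrate-built lower unit. Compound 3 is brominated at C8 (NBS, CH2Cl2, −15 °C) to 8-bromo-5,7,3′,4′-tetra-O-benzyl-3-O-TBS-epicatechin F1. Part of F1 is oxidised (DDQ, 2-ethoxyethanol) to the 8-bromo 4β-(2-ethoxyethoxy) electrophile F2. F2 is coupled with an excess of F1 (TMSOTf, CH2Cl2, −78 °C); with C8 blocked, the nucleophile should react at C6 and give the 8,8″-dibromo 4β→6 dimer F3. Both bromines are then removed by bromine–lithium exchange and protonation (n-BuLi, THF, −78 °C, then MeOH), which should give 27.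

Step 11 (chain attachment). The arylmagnesium is flanked by chlorine and a benzyloxy group, so displacement at the β-branched triflate may be slow, and addition to the ester or decomposition of the triflate may take over. The fallback changes the electrophile to a carbonyl group and removes the extra oxygen afterwards; it sets out from 12 and 14 and comes back at 17. Alcohol 14 is oxidised (Swern) to methyl (4S,5S)-5-formyl-2,2-dimethyl-1,3-dioxolane-4-carboxylate F4. Arylmagnesium 16, made from 12 as in step 11, is added at −78 °C to give the benzylic carbinol F5 as an epimer mixture of no consequence. Ionic deoxygenation (Et3SiH, BF3·OEt2, CH2Cl2, −78 → −40 °C) through the benzylic cation, stabilised by ortho and para ether oxygens, should then give 17.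

Step 19 (ring F closure). The benzylic palladium alkoxide may undergo β-hydride elimination, which would give an aryl ketone and the dechlorinated arene. Carbonate may also move the silyl group from O3 to O2 and open the way to five-membered ring closure. The fallback reverses the polarity of the aryl partner; it sets out from 26 and comes back at 27. Miyaura borylation of the aryl chloride (Pd2(dba)3, 2-dicyclohexylphosphino-2′,4′,6′-triisopropylbiphenyl, B2pin2, KOAc, dioxane, 90 °C) gives the pinacol arylboronate F6. Oxidative copper-mediated Chan–Lam etherification with the free C2 hydroxyl (Cu(OAc)2, pyridine, 4 Å molecular sieves, air, CH2Cl2, rt) then closes ring F, again without breaking the C2–O bond, and should give 27.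

Further compounds
F1 | step 8 | 8-bromo-5,7,3′,4′-tetra-O-benzyl-3-O-TBS-(−)-epicatechin | CC(C)(C)[Si](C)(C)O[C@@H]1Cc2c(OCc9ccccc9)cc(OCc9ccccc9)c(Br)c2O[C@@H]1c1ccc(OCc9ccccc9)c(OCc9ccccc9)c1
F2 | step 8 | 8-bromo-5,7,3′,4′-tetra-O-benzyl-3-O-TBS-4β-(2-ethoxyethoxy)-(−)-epicatechin | CC(C)(C)[Si](C)(C)O[C@@H]1[C@@H](OCCOCC)c2c(OCc9ccccc9)cc(OCc9ccccc9)c(Br)c2O[C@@H]1c1ccc(OCc9ccccc9)c(OCc9ccccc9)c1
F3 | step 8 | 8,8″-dibromo-3,3″-bis-O-TBS-octa-O-benzyl procyanidin B5 | CC(C)(C)[Si](C)(C)O[C@@H]1[C@@H](c3c(OCc9ccccc9)c(Br)c4c(c3OCc9ccccc9)C[C@@H](O[Si](C)(C)C(C)(C)C)[C@@H](c5ccc(OCc9ccccc9)c(OCc9ccccc9)c5)O4)c2c(OCc9ccccc9)cc(OCc9ccccc9)c(Br)c2O[C@@H]1c1ccc(OCc9ccccc9)c(OCc9ccccc9)c1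
F4 | step 11 | methyl (4S,5S)-5-formyl-2,2-dimethyl-1,3-dioxolane-4-carboxylate | O=C[C@H]1OC(C)(C)O[C@@H]1C(=O)OC
F5 | step 11 | benzylic carbinol: 12 with Br replaced by hydroxy[(4R,5S)-5-(methoxycarbonyl)-2,2-dimethyl-1,3-dioxolan-4-yl]methyl (carbinol centre undefined) | CC(C)(C)[Si](C)(C)O[C@@H]1[C@@H](c3c(OCc9ccccc9)cc(Cl)c(C(O)[C@H]4OC(C)(C)O[C@@H]4C(=O)OC)c3OCc9ccccc9)c2c(OCc9ccccc9)cc(OCc9ccccc9)cc2O[C@@H]1c1ccc(OCc9ccccc9)c(OCc9ccccc9)c1
F6 | step 19 | pinacol arylboronate: 26 with Cl replaced by 4,4,5,5-tetramethyl-1,3,2-dioxaborolan-2-yl | CC(C)(C)[Si](C)(C)O[C@@H]1[C@@H](c3c(OCc9ccccc9)cc(B7OC(C)(C)C(C)(C)O7)c(C[C@@H](O[Si](C)(C)C(C)(C)C)[C@H](O)c5ccc(OCc9ccccc9)c(OCc9ccccc9)c5)c3OCc9ccccc9)c2c(OCc9ccccc9)cc(OCc9ccccc9)cc2O[C@@H]1c1ccc(OCc9ccccc9)c(OCc9ccccc9)c1
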